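Two questions wait on this bench, and

- amount of complex with two exchanged at the end, in percent of the starting complex charged for red, green, amber, grey, ochre, in this order
- the course of these numbers from the first flask to the last (hardly changes / rises, then falls / falls all the way / falls, then rises / rises all the way)

 states them.

| flask | starting complex | incoming ligand | capture agent | remark | time |
|---|---|---|---|---|---|
| epsilon | 0.10 M | 1.8 equiv (in portions, 2) | 0.0023 M | run made earlier; portions every 12 h |  |
| delta | 0.10 M | 1.8 equiv (in portions, 2) | 0.0093 M | run made earlier; portions every 12 h |  |
| alpha | 0.10 M | 1.8 equiv (in portions, 2) | 0.028 M | run made earlier; portions every 12 h |  |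
| red | 0.10 M | 1.80 equiv (in portions, 2) | 0.00250 M | the portions of incoming ligand follow each other after 12 h, the first at the start | 40 h |
| green | 0.10 M | 1.80 equiv (in portions, 2) | 0.00500 M | the portions of incoming ligand follow each other after 12 h, the first at the start | 40 h |
| amber | 0.10 M | 1.80 equiv (in portions, 2) | 0.0100 M | the portions of incoming ligand follow each other after 12 h, the first at the start | 40 h |
| grey | 0.10 M | 1.80 equiv (in portions, 2) | 0.0200 M | the portions of incoming ligand follow each other after 12 h, the first at the start | 40 h |
| ochre | 0.10 M | 1.80 equiv (in portions, 2) | 0.0400 M | the portions of incoming ligand follow each other after 12 h, the first at the start | 40 h |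

- epsilon (time / h: complex with two exchanged / %, starting complex / %): 3.00: 0.6, 89.0; 6.00: 0.5, 83.9; 12.0: 0.8, 78.7; 20.0: 4.2, 66.0; 40.0: 5.6, 67.8
- delta (time / h: complex with two exchanged / %, starting complex / %): 8.00: 1.1, 81.0; 15.0: 3.0, 70.3; 25.0: 4.9, 64.3; 30.0: 4.6, 64.0; 40.0: 4.8, 66.0
- alpha (time / h: complex with two exchanged / %, starting complex / %): 8.00: 1.0, 81.3; 15.0: 2.0, 69.2; 25.0: 3.6, 62.3; 30.0: 3.5, 61.7; 40.0: 3.8, 61.5

(scatter of a reading: 0.3 percentage points)

- "hardly changes" means that all values lie within two and a half points (for a concentration: within two and a half percent of the largest)

When you take over, each flask has been charged with starting complex, capture agent and the first portion of incoming ligand, and the second portion goes in at 12 h. Keep that time, because in the epsilon run complex with two exchanged stands at 0.8% after 12.0 h and at 4.2% after 20.0 h, so the rise you are watching follows that addition. By the time you read the delta run's later points, it has levelled off: 4.9% after 25.0 h and 4.8% after 40.0 h.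

From flask to flask the charge of capture agent is the setting that changes, so set the end readings of complex with two exchanged against that charge. Between epsilon and alpha, [capture agent] rises by 0.0257 M and the final product falls by 1.8 percentage points, on readings that scatter by 0.3 points. Dividing gives the capture cost, the moles of complex with two exchanged lost per mole of capture agent charged: 0.0700.

Running a straight line from the epsilon end point at this cost, I expect 5.59% in red and 2.96% in ochre. That is a steady fall of 2.6 points, which narrowly clears the band for "hardly changes". Watch red against green: the line moves by 0.18 points between them, against a scatter of 0.3 points.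

The forecast reads 5.6%, 5.2%, 4.7%, 4% and 3.2%, falls all the way, on the view that “A smooth, gentle fall fits these points”, and it ends higher than my line in ochre.

The flasks give 5.36%, 5.12%, 4.67%, 3.90% and 2.77%, and the course falls all the way.

    starting complex + incoming ligand ⇌ leaving ligand + complex with one exchanged (K = 0.810, k = 1.70 × 10⁻⁴ L mol⁻¹ s⁻¹)
    complex with one exchanged + incoming ligand ⇌ leaving ligand + complex with two exchanged (K = 0.700, k = 8.40 × 10⁻⁵ L mol⁻¹ s⁻¹)
    2 incoming ligand → self-condensation product (k = 3.50 × 10⁻⁴ L mol⁻¹ s⁻¹)
    complex with one exchanged + capture agent → trapped intermediate (k = 7.40 × 10⁻⁴ L mol⁻¹ s⁻¹)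

Between red and ochre the capture cost comes out at 0.0691, against my 0.0700, and carried from red to amber it gives 4.83% where amber stands at 4.67%. After 40.0 h in red, the forward second exchange of complex with one exchanged runs 6.51 times as fast as its capture. In ochre at that time, capture runs 9.93 times as fast as that exchange, and trapped intermediate stands at 28.7% against 2.28% in red.

(All runs stem from a simulated flask for substances that don't exist; the scatter is artificial.)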